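## Retrosynthetic overview

1. Target 21 ⇐ β-boryl spiro-butenolide 19 (face-selective CuH reduction, then B→OH) ⇐ tricyclic enone 15 + methyl propiolate 16 (acetylide as a β-acylvinyl anion).
2. 15 ⇐ ester-tethered intramolecular Diels–Alder of silyloxydiene/ynoate 12 (bonds C9–C3 and C1–C2), then enol-ether cleavage and alkene transposition.
3. Dienyl ketone 8 ⇐ key bond C8–C10: alkenyl iodide 3 + the formyl carbon of aldehyde 7 used as an acyl-anion equivalent (Ni/photoredox HAT acyl radical).
4. 3 ⇐ (R)-4-silyloxycyclopentenone 1 (sets C5, C7); 7 ⇐ (S)-carvone 4 (sets C4′).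
5. Ring order: cyclopentane (bought) → cyclohexene and bridging γ-lactone together (one cycloaddition) → spiro γ-lactone last.

Assumption: 1, 4, 10 and 16 are bought as catalogue compounds.

Atom labels used below: cyclohexene C1(=C2)–C3–C9–C8–C10; cyclopentane C5(O)–C6–C7(Me,OH)–C8–C9; C14 = carbonyl of the bridging lactone C3–C14(=O)–O–C5; spiro-lactone C10–C11(OH)–C12–C13(=O)–O; C4′ = side-chain stereocentre on C1.

## Route

Step 1
Reactants: 1 (R)-4-(tert-butyldimethylsilyloxy)cyclopent-2-en-1-one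
Product: 2 (R)-4-(tert-butyldimethylsilyloxy)-2-iodocyclopent-2-en-1-one
Conditions: I2, pyridine, CH2Cl2, 0 → 23 °C
Reagents that add atoms: iodine, II
Why: Johnson α-iodination of an enone (pyridine conjugate addition, iodination of the enolate, E1cB loss of pyridine) puts iodine on the α-carbon (future C8) and leaves the C5 stereocentre untouched.

Step 2
Reactants: 2 (R)-4-(tert-butyldimethylsilyloxy)-2-iodocyclopent-2-en-1-one
Product: 3 (1S,4R)-4-(tert-butyldimethylsilyloxy)-2-iodo-1-methylcyclopent-2-en-1-ol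
Conditions: MeMgBr, THF, −78 °C; aq NH4Cl
Reagents that add atoms: methylmagnesium bromide, C[Mg]Br
Why: Grignard 1,2-addition to the enone carbonyl occurs anti to the C5 silyloxy group, so the new C7–OH is cis to C5–O (sets C7).

Step 3
Reactants: 4 (S)-(+)-carvone
Product: 5 (1S,4S,6S)-1-methyl-4-(prop-1-en-2-yl)-7-oxabicyclo[4.1.0]heptan-2-one
Conditions: 30% H2O2, NaOH (cat.), MeOH, 0 °C
Reagents that add atoms: hydrogen peroxide, OO
Why: Weitz–Scheffer nucleophilic epoxidation attacks only the enone (not the isopropenyl group), anti to the isopropenyl substituent; the two new centres are excised in step 4.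

Step 4
Reactants: 5 (1S,4S,6S)-1-methyl-4-(prop-1-en-2-yl)-7-oxabicyclo[4.1.0]heptan-2-one
Product: 6 (3S)-5-oxo-3-(prop-1-en-2-yl)pentanoic acid
Conditions: H5IO6 (2.5 equiv), THF/H2O, 0 → 23 °C
Reagents that add atoms: periodic acid, OI(=O)(O)(O)(O)O; water, O
Why: Acidic epoxide hydrolysis followed by Malaprade-type periodate cleavage of the diol and of the resulting 1,2-diketone excises the C(Me) carbon as acetic acid; the stereocentre is β to both new carbonyls and cannot epimerise.

Step 5
Reactants: 6 (3S)-5-oxo-3-(prop-1-en-2-yl)pentanoic acid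
Product: 7 methyl (3S)-5-oxo-3-(prop-1-en-2-yl)pentanoate
Conditions: MeI, KHCO3, DMF, 23 °C
Reagents that add atoms: iodomethane, CI
Why: Carboxylate O-alkylation (SN2) under weak base esterifies the acid without touching the aldehyde.

Step 6
Reactants: 3 (1S,4R)-4-(tert-butyldimethylsilyloxy)-2-iodo-1-methylcyclopent-2-en-1-ol; 7 methyl (3S)-5-oxo-3-(prop-1-en-2-yl)pentanoate
Product: 8 methyl (3S)-5-[(3R,5S)-3-(tert-butyldimethylsilyloxy)-5-hydroxy-5-methylcyclopent-1-en-1-yl]-5-oxo-3-(prop-1-en-2-yl)pentanoate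
Conditions: NiBr2·dme (10 mol %), dtbbpy (10 mol %), Ir[dF(CF3)ppy]2(dtbbpy)PF6 (1 mol %), quinuclidine (20 mol %), K2CO3, 1,4-dioxane, blue LED, 23 °C
Reagents that add atoms: none
Why: Proposed new method: the photogenerated quinuclidinium radical cation abstracts the hydridic formyl H of 7, the nucleophilic acyl radical (an acyl-anion equivalent) is captured by the alkenyl–Ni(II) species from oxidative addition of 3, and reductive elimination from Ni(III) gives the enone, joining two carbons that are both electrophilic in their parent forms; the closest known reaction is the Ni/photoredox/HAT aldehyde C–H acylation of aryl and alkyl bromides, extended here to a hindered cyclic alkenyl iodide, and no stereocentre is formed or touched (C4′ is β to the radical; 4-exo/5-endo closure onto isopropenyl is disfavoured).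

Step 7
Reactants: 8 methyl (3S)-5-[(3R,5S)-3-(tert-butyldimethylsilyloxy)-5-hydroxy-5-methylcyclopent-1-en-1-yl]-5-oxo-3-(prop-1-en-2-yl)pentanoate
Product: 9 methyl (3S)-5-[(3R,5S)-3,5-dihydroxy-5-methylcyclopent-1-en-1-yl]-5-oxo-3-(prop-1-en-2-yl)pentanoate
Conditions: HF·pyridine, pyridine, THF, 0 → 23 °C
Reagents that add atoms: none
Why: Fluoride desilylation under buffered acidic conditions frees the allylic C5–OH without the base that would isomerise the γ-hydroxy enone to a 1,4-diketone.

Step 8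
Reactants: 9 methyl (3S)-5-[(3R,5S)-3,5-dihydroxy-5-methylcyclopent-1-en-1-yl]-5-oxo-3-(prop-1-en-2-yl)pentanoate; 10 propiolic acid
Product: 11 (1R,4S)-4-hydroxy-3-[(3S)-5-methoxy-5-oxo-3-(prop-1-en-2-yl)pentanoyl]-4-methylcyclopent-2-en-1-yl prop-2-ynoate
Conditions: DIC, DMAP (5 mol %), CH2Cl2, −20 → 0 °C
Reagents that add atoms: none
Why: Steglich-type esterification acylates only the secondary allylic C5–OH (the tertiary C7–OH is too hindered), attaching the dienophile with retention at C5.

Step 9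
Reactants: 11 (1R,4S)-4-hydroxy-3-[(3S)-5-methoxy-5-oxo-3-(prop-1-en-2-yl)pentanoyl]-4-methylcyclopent-2-en-1-yl prop-2-ynoate
Product: 13 bis-TES tricyclic cyclohexa-1,4-diene lactone (C8=C10–OTES enol ether; C2=C3 conjugated to C14; C7–OTES), via bis-TES dienol ether 12 (not isolated)
Conditions: TESOTf (2.5 equiv), Et3N (3 equiv), CH2Cl2, −78 → 0 °C; then PhMe, 80 °C
Reagents that add atoms: triethylsilyl trifluoromethanesulfonate, CC[Si](CC)(CC)OS(=O)(=O)C(F)(F)F
Why: Soft enolisation at the only enolisable α-carbon (C1) gives the (Z)-2-silyloxydiene C9=C8–C10(OTES)=C1, which undergoes a type-1 intramolecular Diels–Alder reaction with the tethered ynoate; the three-atom ester tether fixes the regiochemistry (C9–C3, C1–C2) and forces addition on the C5–O face, so C9–C3 is cis to C5–O and the bridging lactone closes in the same event.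

Step 10
Reactants: 13 bis-TES tricyclic cyclohexa-1,4-diene lactone
Product: 15 tricyclic enone-lactone (C10 ketone; C1=C2; cis-fused at C8/C9 and C3/C9; free C7–OH), via deconjugated keto-lactone 14 (not isolated)
Conditions: HF·pyridine, THF, 0 °C; then DBU (0.3 equiv), CH2Cl2, 0 °C
Reagents that add atoms: none
Why: Protodesilylation of the enol ether and the tertiary TES ether gives ketone 14, then base-mediated deconjugation/reconjugation (γ-deprotonation at the doubly activated C1–H, reprotonation at C3) moves the alkene into conjugation with the C10 ketone; C8 equilibrates to the cis ring fusion and C3 protonates to the cis-fused lactone.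

Step 11
Reactants: 15 tricyclic enone-lactone; 16 methyl propiolate
Product: 17 C10 tertiary propargylic alcohol (methyl 3-(C10-hydroxy)prop-2-ynoate adduct)
Conditions: 16, LDA, THF, −78 °C; CeCl3; then 15, −78 °C
Reagents that add atoms: none
Why: 1,2-addition of the weakly basic cerium acetylide (a β-acylvinyl-anion, homoenolate-type donor) to the enone carbonyl occurs from the convex face, anti to the cyclopentane and C7, which sets C10 with the new carbon cis to H8.

Step 12
Reactants: 17 C10 tertiary propargylic alcohol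
Product: 19 β-boryl spiro-butenolide (Bpin on C11), via Z-β-boryl hydroxy enoate 18 (not isolated)
Conditions: B2pin2 (1.1 equiv), CuCl (5 mol %), Xantphos (5 mol %), NaOtBu (10 mol %), MeOH (2 equiv), THF, 23 °C; then PPTS (cat.), CH2Cl2
Reagents that add atoms: bis(pinacolato)diboron, CC1(C)OB(OC1(C)C)B1OC(C)(C)C(C)(C)O1
Why: Cu-catalysed β-boration of the ynoate (syn borylcupration, then protonation) puts boron on C11 and places C10–OH cis to the ester, so lactonisation closes the spiro-butenolide.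

Step 13
Reactants: 19 β-boryl spiro-butenolide
Product: 21 target CNP0148106.2, via C11 pinacol boronate 20 (not isolated)
Conditions: Cu(OAc)2 (5 mol %), DTBM-SEGPHOS (matched enantiomer, 5.5 mol %), (MeO)2MeSiH, t-BuOH, THF, 0 °C; then NaBO3·4H2O, THF/H2O, 23 °C
Reagents that add atoms: sodium perborate, [Na+].[Na+].O[B-]1(O)OO[B-](O)(O)OO1
Why: CuH conjugate reduction of the β-boryl butenolide delivers hydride to C11 from the less hindered face (the C8–H side, anti to the C1 side chain; the chiral ligand is chosen to reinforce this), leaving boron syn to C1, and stereoretentive perborate oxidation gives the (S)-C11 alcohol.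

## Compound list

1 | (R)-4-(tert-butyldimethylsilyloxy)cyclopent-2-en-1-one | O=C1C=C[C@H](O[Si](C)(C)C(C)(C)C)C1 | starting material
2 | (R)-4-(tert-butyldimethylsilyloxy)-2-iodocyclopent-2-en-1-one | O=C1C(I)=C[C@H](O[Si](C)(C)C(C)(C)C)C1 | intermediate
3 | (1S,4R)-4-(tert-butyldimethylsilyloxy)-2-iodo-1-methylcyclopent-2-en-1-ol (OH cis to OTBS) | CC(C)(C)[Si](C)(C)O[C@@H]1C[C@](C)(O)C(I)=C1 | intermediate
4 | (S)-(+)-carvone | C=C(C)[C@@H]1CC(=O)C(C)=CC1 | starting material
5 | (1S,4S,6S)-1-methyl-4-(prop-1-en-2-yl)-7-oxabicyclo[4.1.0]heptan-2-one (epoxide anti to isopropenyl) | C=C(C)[C@@H]1CC(=O)[C@@]2(C)O[C@H]2C1 | intermediate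
6 | (3S)-5-oxo-3-(prop-1-en-2-yl)pentanoic acid | C=C(C)[C@H](CC(=O)O)CC=O | intermediate
7 | methyl (3S)-5-oxo-3-(prop-1-en-2-yl)pentanoate | C=C(C)[C@H](CC(=O)OC)CC=O | intermediate
8 | methyl (3S)-5-[(3R,5S)-3-(tert-butyldimethylsilyloxy)-5-hydroxy-5-methylcyclopent-1-en-1-yl]-5-oxo-3-(prop-1-en-2-yl)pentanoate | C=C(C)[C@H](CC(=O)OC)CC(=O)C1=C[C@H](O[Si](C)(C)C(C)(C)C)C[C@]1(C)O | intermediate
9 | methyl (3S)-5-[(3R,5S)-3,5-dihydroxy-5-methylcyclopent-1-en-1-yl]-5-oxo-3-(prop-1-en-2-yl)pentanoate | C=C(C)[C@H](CC(=O)OC)CC(=O)C1=C[C@H](O)C[C@]1(C)O | intermediate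
10 | propiolic acid | C#CC(=O)O | starting material
11 | (1R,4S)-4-hydroxy-3-[(3S)-5-methoxy-5-oxo-3-(prop-1-en-2-yl)pentanoyl]-4-methylcyclopent-2-en-1-yl prop-2-ynoate | C=C(C)[C@H](CC(=O)OC)CC(=O)C1=C[C@H](OC(=O)C#C)C[C@]1(C)O | intermediate
12 | bis-TES (Z)-dienol ether of 11 (C10–OTES, C10=C1 Z; C7–OTES; propiolate on C5–O) | C=C(C)[C@H](CC(=O)OC)/C=C(O[Si](CC)(CC)CC)/C1=C[C@H](OC(=O)C#C)C[C@]1(C)O[Si](CC)(CC)CC | intermediate
13 | bis-TES tricyclic cyclohexa-1,4-diene lactone (C8=C10–OTES; C2=C3; H1 cis to H9; lactone cis on C5/C9) | C=C(C)[C@H](CC(=O)OC)[C@@H]1C=C2C(=O)O[C@@H]3C[C@](C)(O[Si](CC)(CC)CC)C([C@H]23)=C1O[Si](CC)(CC)CC | intermediate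
14 | deconjugated keto-lactone (C10 ketone, C2=C3, C1–H; drawn as the cis-fused C8 epimer) | C=C(C)[C@H](CC(=O)OC)[C@@H]1C=C2C(=O)O[C@@H]3C[C@](C)(O)[C@@H]([C@H]23)C1=O | intermediate
15 | tricyclic enone-lactone (C10 ketone, C1=C2; H3, H8, H9 all cis; C5–O and C7–OH on the opposite face) | C=C(C)[C@H](CC(=O)OC)C1=C[C@@H]2C(=O)O[C@@H]3C[C@](C)(O)[C@@H]([C@H]23)C1=O | intermediate
16 | methyl propiolate | C#CC(=O)OC | starting material
17 | C10 tertiary propargylic alcohol (alkynoate cis to H8, C10–OH on the C7 face) | C=C(C)[C@H](CC(=O)OC)C1=C[C@@H]2C(=O)O[C@@H]3C[C@](C)(O)[C@@H]([C@H]23)[C@@]1(O)C#CC(=O)OC | intermediate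
18 | Z-β-boryl γ-hydroxy enoate (Bpin on C11; C10 and CO2Me cis) | C=C(C)[C@H](CC(=O)OC)C1=C[C@@H]2C(=O)O[C@@H]3C[C@](C)(O)[C@@H]([C@H]23)[C@@]1(O)/C(B4OC(C)(C)C(C)(C)O4)=C\C(=O)OC | intermediate
19 | β-boryl spiro-butenolide (C11–Bpin, C11=C12) | C=C(C)[C@H](CC(=O)OC)C1=C[C@@H]2C(=O)O[C@@H]3C[C@](C)(O)[C@@H]([C@H]23)[C@]12OC(=O)C=C2B4OC(C)(C)C(C)(C)O4 | intermediate
20 | C11 pinacol boronate of the spiro-lactone (boron syn to C1) | C=C(C)[C@H](CC(=O)OC)C1=C[C@@H]2C(=O)O[C@@H]3C[C@](C)(O)[C@@H]([C@H]23)[C@]12OC(=O)C[C@@H]2B4OC(C)(C)C(C)(C)O4 | intermediate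
21 | CNP0148106.2 (C4′ S, C3 S, C5 R, C7 S, C8 R, C9 R, C10 S, C11 S) | C=C(C)[C@H](CC(=O)OC)C1=C[C@@H]2C(=O)O[C@@H]3C[C@](C)(O)[C@@H]([C@H]23)[C@]12OC(=O)C[C@@H]2O | target

## Step count and risks

Total step count: 13. Longest linear sequence: 11 (steps 3–13, from (S)-carvone 4 to the target); steps 1–2 are a two-step side branch that joins at step 6.

Steps most likely to fail:

Step 6 (acyl-radical/alkenyl iodide coupling). The alkenyl iodide is hindered and the aldehyde carries allylic C–H bonds that could compete in hydrogen abstraction. The fallback sets out from 3 and 7 and returns at 8. A Nozaki–Hiyama–Kishi coupling (CrCl2, cat. NiCl2, DMF) uses 3 as the nucleophile and 7 as a normal electrophile to give the secondary allylic alcohol F1 (epimer mixture at C10). Dess–Martin oxidation of F1 then gives 8.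

Step 9 (enol silylation next to a terminal propiolate, then cycloaddition). Et3N/TESOTf may add to or C-silylate the acidic ynoate before the diene forms. The fallback sets out from 9 and returns at 15, replacing the alkyne by an alkyne-equivalent alkene. DIC esterification of 9 with (E)-3-(phenylsulfonyl)acrylic acid gives the sulfonylacrylate ester F2, which has no acidic C–H. TESOTf/Et3N gives the bis-TES dienol ether F3, which cyclises to the sulfonyl cycloadduct F4. HF·pyridine then DBU removes the silyl groups and eliminates benzenesulfinate from C2 by E1cB through the C10 ketone enolate. This gives 15 directly, with the C1=C2 alkene formed by elimination and not by isomerisation.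

Step 13 (facial selectivity at C11 and a hindered conjugate reduction). If hydride delivery is unselective or fails, the fallback sets out from 17 and returns at 20, delivering boron instead of hydrogen to the prochiral carbon. Lindlar semi-hydrogenation of 17 gives the Z-hydroxy enoate F5, which lactonises to the unsubstituted spiro-butenolide F6. Cu-catalysed asymmetric β-boration (B2pin2, CuCl, NaOtBu, Josiphos-type ligand, MeOH) then adds Bpin to C11 under ligand control to give 20. Oxidation of 20 proceeds as in step 13.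

## Further compounds

F1 | step 6 | methyl (3S)-5-[(3R,5S)-3-(tert-butyldimethylsilyloxy)-5-hydroxy-5-methylcyclopent-1-en-1-yl]-5-hydroxy-3-(prop-1-en-2-yl)pentanoate (C10 epimer mixture) | C=C(C)[C@H](CC(=O)OC)CC(O)C1=C[C@H](O[Si](C)(C)C(C)(C)C)C[C@]1(C)O
F2 | step 9 | (E)-3-(phenylsulfonyl)acrylate ester of 9 at C5–O | C=C(C)[C@H](CC(=O)OC)CC(=O)C1=C[C@H](OC(=O)/C=C/S(=O)(=O)c2ccccc2)C[C@]1(C)O
F3 | step 9 | bis-TES (Z)-dienol ether of F2 | C=C(C)[C@H](CC(=O)OC)/C=C(O[Si](CC)(CC)CC)/C1=C[C@H](OC(=O)/C=C/S(=O)(=O)c2ccccc2)C[C@]1(C)O[Si](CC)(CC)CC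
F4 | step 9 | bis-TES sulfonyl cycloadduct (C2–SO2Ph trans to C14; C8=C10–OTES) | C=C(C)[C@H](CC(=O)OC)[C@@H]1[C@@H](S(=O)(=O)c4ccccc4)[C@@H]2C(=O)O[C@@H]3C[C@](C)(O[Si](CC)(CC)CC)C([C@H]23)=C1O[Si](CC)(CC)CC
F5 | step 13 | Z-γ-hydroxy enoate from semi-hydrogenation of 17 | C=C(C)[C@H](CC(=O)OC)C1=C[C@@H]2C(=O)O[C@@H]3C[C@](C)(O)[C@@H]([C@H]23)[C@@]1(O)/C=C\C(=O)OC
F6 | step 13 | spiro-butenolide (C11=C12, no boron) | C=C(C)[C@H](CC(=O)OC)C1=C[C@@H]2C(=O)O[C@@H]3C[C@](C)(O)[C@@H]([C@H]23)[C@]12OC(=O)C=C2
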